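## The problem

The target **27** is a C30 terpenoid built on a trans-fused decalin (ring A C1–C5/C10, ring B C5–C10, labdane-type locants). Ring A carries a C3 ketone next to a C4 gem-dimethyl group; C10 bears an angular methyl; C8 is a tertiary 8α-hydroxy/8β-methyl carbinol; C9 carries a sixteen-carbon chain (C11 onward) with two E-trisubstituted alkenes and a terminal prenyl unit. Four contiguous stereocentres (5R, 8R, 9R, 10S; 5α-H, 10β-CH3, 9β-chain, 8α-OH) have to be set, two of them fully substituted. They can be made to control one another in a relay. The C8 carbinol can place the C9 substituent trans to its oxygen. The C9 substituent and the 8β-methyl then screen the β-face at C10. The 10β-methyl in turn fixes the trans ring fusion at C5 when a C4=C5 enone is reduced. The polyene chain is the fragile part: it will not survive protic or Lewis acid (cation–olefin cyclisation, alkene migration), electrophilic oxidants or hydrogenation, and the tertiary C8 alcohol eliminates under acid. The chain therefore has to arrive late, with its alkene geometry already fixed, under neutral metal-catalysed conditions. The feature that opens the molecule is ring A itself. C1–C2–C3(=O)–C4(CH3) is the carbon skeleton of ethyl vinyl ketone, and a 4,4-dimethyl-3-ketone fused at C5–C10 next to an angular methyl is the reductive-methylation product of a 4-methyl-4-en-3-one. That enone is what a ring B 2-methylcyclohexanone (C5 carbonyl, C10 methyl) gives on Robinson annulation.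

## Retrosynthesis

**Chain last (27 ⇒ 26 ⇒ 17 + 24).** After the O–Si cut, the C12–C13 bond between an sp3 and an sp2 carbon is cut. A cut one bond further in (C11–C12) would put a carbanion or leaving group on C11, a neopentyl-type carbon between two fully substituted centres. A cut at C13=C14 would demand an E-selective olefination to a trisubstituted alkene. The C12–C13 cut lets the geometry travel intact in iodide **24** and reduces the C9 substituent of **17** to a vinyl group. **17** is a C16 bicycle with no sensitive alkene. The forward B-alkyl Suzuki–Miyaura coupling must hydroborate the vinyl group without reducing the C3 ketone and must leave the triene untouched.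

**Iodide (24 ⇒ 22 ⇒ 21 ⇒ 18 + 19).** The C14–CH3 and C13–I bonds are traced to methylalumination/iodination of alkyne **22**, and C15–C16 to propargylation of geranyl bromide **19** with silylpropyne **18**. Against an olefination of a methyl ketone, carbometalation gives the E-alkene only. The forward steps ask for SN2 (not SN2') alkylation and syn carbometalation.

**Gem-dimethyl and ring fusion (17 ⇒ 15).** One C4–CH3 bond and the C5–H bond are removed together, giving the 4-methyl-4-en-3-one **15**. Bringing both C4 methyls in before ring closure would give up the enone, and with it the means of setting C5. **15** has one stereocentre and one quaternary carbon fewer. The reductive methylation must protonate C5 anti to the 10β-methyl and trap the C3–C4 enolate before it equilibrates toward C2.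

**Ring A (15 ⇒ 11 + 12, key step).** C4=C5 and C1–C10 are cut, which removes ring A, four carbons and the all-carbon quaternary centre, and leaves the monocyclic ketone **11** and ethyl vinyl ketone **12**. Cuts through ring B would leave the C8/C9/C10 triad to be made on a bicycle. This cut leaves a cyclohexanone whose only permanent stereocentres are C8 and C9. The annulation must alkylate the more substituted α-carbon (C10, not C6), and on the α-face.

**C10 methyl and C9 vinyl (11 ⇒ 9 ⇒ 8 + 5).** The C10–CH3 bond is cut to the C5=C10 silyl enol ether **9**, and the C9–C11 bond to enone **8** and vinylmagnesium bromide **5**. The neighbouring plan, trans-diaxial opening of a 1-methylcyclohexene oxide by a vinyl cuprate, would fix C8/C9 rigorously. It then has to place the C10 methyl on the more hindered α-carbon of a 3-substituted cyclohexanone, which needs a blocking detour, and it needs an asymmetric epoxidation whose selectivity on this alkene class is uncertain. Conjugate addition delivers the C10 enolate regiospecifically. The price is that the vinyl group must enter anti to the C8 silyloxy group.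

**Ring B (8 ⇒ 7 ⇒ 6 ⇒ 4 + 5; 4 ⇒ 2 ⇒ 1).** C9=C10 is cut by ring-closing metathesis and C5–C10 by Grignard addition, back to aldehyde **4**. **4** is the ozonolysis product of the silyl ether **2** of (R)-linalool **1**. The tertiary carbinol C8 is therefore bought, not made: C3 of linalool becomes C8, its vinyl CH becomes C9 and its C4–C6 become C7–C5. The forward steps ask only for chemoselective cleavage of the trisubstituted alkene in the presence of the vinyl group.

## Roads not taken

**Alternative 1: intramolecular furan Diels–Alder for both rings.** The cut is C5–C10 and C8–C9 at once. In the forward step, Me2AlCl would activate the E-enoate of the acyclic furan **A2**; the 2-methylfuran adds across C9=C10 to give the 5,8-oxygen-bridged tricycle **A1**. Merits: both rings, the quaternary C10 and the oxygenated C8 are formed in one step, and the C3 oxygen and C4 gem-dimethyl are in place beforehand. In ring-forming economy this road is better than the chosen one, which closes one ring in its key step. Weak points for this target: the dienophile is a β,β-disubstituted enoate and the furan terminus sits next to the quaternary C4, so the reversible furan cycloaddition has little driving force. The absolute sense at four new centres rests on the remote C3 silyloxy group. After **A1**, the C5–O bond must be cleaved with net retention to give 5α-H, the C6=C7 alkene reduced, C11 homologated by one carbon before the chain can be attached, and C3 deprotected and oxidised. Against this the chosen plan sets reliability: each centre is set by its direct neighbour, and no C–O bond has to be replaced by C–H at a ring fusion.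

**Alternative 2: ketyl–olefin closure of ring B.** The cut is C8–C9. In the forward step SmI2 (HMPA, t-BuOH) would turn the methyl ketone of the seco compound **A4** into a ketyl that adds 6-exo to C9 of the enoate, giving hydroxy ester **A3**. Merits: C8 and C9 are created together in a reaction with a well-understood anti preference between the oxygen and the new side arm, and the trans relationship at C5/C10 is already present. At C8/C9 this is stereochemically the safest of the four roads, safer than the substrate-controlled conjugate addition used here. Weak points: **A4** is a cyclohexane with two adjacent fully substituted carbons flanking C5, and preparing it as a single enantiomer means building and then cleaving ring B, which costs more steps than the whole of ring A in the chosen plan. The radical must also add next to the quaternary C10. The C12 ester must be reduced and activated before chain coupling, and the C3 silyl ether deprotected and oxidised. The chosen plan accepts the less certain facial selectivity at C9 in return for a far shorter route, and keeps a catalyst-controlled fallback for it.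

**Alternative 3: vinylcyclohexene Diels–Alder for ring B.** The cut is C7–C8 and C9–C10. In the forward step the ring A diene **A6** and methyl but-2-ynoate **A7** would react thermally in a sealed tube to give the 5,8-diene ester **A5**. Merits: it is the most convergent road; two simple pieces give the quaternary C10, the C8 methyl and C11 in one intermolecular step. Weak points: **A5** leaves C5, C8 and C9 unset. The tetrasubstituted, ester-conjugated C8=C9 alkene would have to be converted into the 8α-carbinol and 9α-H, and the C5=C6 alkene reduced to 5α-H, all on hindered alkenes. The one resident stereocentre (C3) is 1,4 to C10 and unlikely to control the face of cycloaddition, which fixes the absolute configuration. A diene with a fully substituted terminus and an internal ynoate needs forcing conditions. The chosen plan is less convergent in the ring system but has the C8 oxygen from the first step and sets each later centre from the one before.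

Key step: step 8

Assumption: commercial (R)-(−)-linalool of high enantiomeric purity is the source of C8; labdane locants (C1–C10 in the decalin, chain from C11) are used for all intermediates.

## Route

Step 1
Reactants: 1 (R)-(−)-linalool
Product: 2 (R)-triethyl[(3,7-dimethylocta-1,6-dien-3-yl)oxy]silane
Conditions: TESOTf, 2,6-lutidine, CH2Cl2, −78 → 0 °C
Reagents that add atoms: triethylsilyl trifluoromethanesulfonate CC[Si](CC)(CC)OS(=O)(=O)C(F)(F)F
Why: Silyl triflate/hindered-base silylation of a tertiary allylic alcohol; the carbinol centre (future C8) is not touched.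

Step 2
Reactants: 2 (R)-triethyl[(3,7-dimethylocta-1,6-dien-3-yl)oxy]silane
Product: 4 (R)-4-methyl-4-(triethylsilyloxy)hex-5-enal, via ozonide 3 (not isolated)
Conditions: O3, CH2Cl2, −78 °C, Sudan Red 7B end-point; then PPh3, −78 °C → rt
Reagents that add atoms: ozone [O-][O+]=O
Why: Chemoselective ozonolysis: electrophilic ozone attacks the electron-rich trisubstituted alkene much faster than the vinyl group, which is deactivated by the allylic oxygen and shielded by the quaternary carbon; the dye end-point limits ozone to one equivalent and PPh3 reduces the ozonide.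

Step 3
Reactants: 4 (R)-4-methyl-4-(triethylsilyloxy)hex-5-enal; 5 vinylmagnesium bromide
Product: 6 (6R)-6-methyl-6-(triethylsilyloxy)octa-1,7-dien-3-ol (both C3 epimers)
Conditions: THF, −78 → 0 °C; aqueous work-up
Reagents that add atoms: none
Why: Grignard 1,2-addition to an unhindered aldehyde forms C5–C10; the new carbinol centre is formed unselectively and is erased by the oxidation in step 5.

Step 4
Reactants: 6 (6R)-6-methyl-6-(triethylsilyloxy)octa-1,7-dien-3-ol
Product: 7 (4R)-4-methyl-4-(triethylsilyloxy)cyclohex-2-en-1-ol (both C1 epimers)
Conditions: second-generation Grubbs catalyst RuCl2(=CHPh)(PCy3)(H2IMes) (3 mol%), CH2Cl2 (0.01 M), 40 °C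
Reagents that add atoms: none
Why: Ring-closing metathesis of a 1,7-diene to the cyclohexene (C9=C10), driven by loss of ethylene; a secondary allylic alcohol and a tertiary allylic silyl ether are established partners for the Ru carbene.

Step 5
Reactants: 7 (4R)-4-methyl-4-(triethylsilyloxy)cyclohex-2-en-1-ol
Product: 8 (R)-4-methyl-4-(triethylsilyloxy)cyclohex-2-en-1-one
Conditions: activated MnO2, CH2Cl2, rt
Reagents that add atoms: none
Why: Allylic alcohol oxidation with MnO2; both epimers converge on one enone and the silyl ether is inert.

Step 6
Reactants: 8 (R)-4-methyl-4-(triethylsilyloxy)cyclohex-2-en-1-one; 5 vinylmagnesium bromide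
Product: 9 triethyl{[(1R,2R)-1-methyl-4-(trimethylsilyloxy)-2-vinylcyclohex-3-en-1-yl]oxy}silane
Conditions: CuBr·SMe2 (10 mol%), TMSCl, DMPU, THF, −78 °C; Et3N, then aqueous NaHCO3
Reagents that add atoms: chlorotrimethylsilane C[Si](C)(C)Cl
Why: Copper-catalysed, TMSCl-accelerated conjugate addition of a Grignard reagent; the vinyl group should enter C9 anti to the pseudoaxial C8–O bond in the half-chair that keeps the methyl (larger A-value) pseudoequatorial and aligns σ*(C–O) with the enone π-system, giving vinyl trans to oxygen, and TMSCl traps the enolate regiospecifically as the C5=C10 silyl enol ether.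

Step 7
Reactants: 9 triethyl{[(1R,2R)-1-methyl-4-(trimethylsilyloxy)-2-vinylcyclohex-3-en-1-yl]oxy}silane
Product: 11 (2R,3R,4R)-2,4-dimethyl-4-(triethylsilyloxy)-3-vinylcyclohexan-1-one, via lithium enolate 10 (not isolated)
Conditions: MeLi, THF, 0 °C → rt; then MeI, DMPU, −78 → 0 °C
Reagents that add atoms: iodomethane CI
Why: MeLi cleaves the enol O–Si bond to release the regiodefined lithium enolate, which is C-methylated at C10 before it can equilibrate; MeI enters anti to the vicinal vinyl group, but C10 is re-enolised in step 8, so its configuration is immaterial.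

Step 8
Reactants: 11 (2R,3R,4R)-2,4-dimethyl-4-(triethylsilyloxy)-3-vinylcyclohexan-1-one; 12 ethyl vinyl ketone
Product: 15 (4aR,5R,6R)-1,4a,6-trimethyl-6-(triethylsilyloxy)-5-vinyl-4,4a,5,6,7,8-hexahydronaphthalen-2(3H)-one, via Michael adduct 13 (not isolated), via ketol 14 (not isolated)
Conditions: 12 (1.5 equiv, slow addition), KOH (0.3 equiv), MeOH, 0 °C → rt; then KOH (2 equiv), 65 °C
Reagents that add atoms: none
Why: Robinson annulation (Michael addition, aldol closure, dehydration), the closest known reaction type being the annulation of 2-methyl- and 2,3-dialkylcyclohexanones with alkyl vinyl ketones. In methanolic hydroxide the two enolates of 11 interconvert, and the more substituted C5=C10 enolate adds to 12, forming C1–C10 and giving diketone 13. The ethyl ketone then enolises toward C4 and closes on the C5 carbonyl in a 6-(enolendo)-exo-trig aldol to ketol 14, forming C4–C5 and ring A; loss of water on heating gives the tetrasubstituted enone and drains the reversible steps before it. The only new stereocentre is C10, and in the half-chair enolate the β-face is screened in both conformers: by the pseudoaxial C9 vinyl group when allylic strain with the C10 methyl is relieved, and by the axial 8β-methyl (1,3 to C10) in the other. 12 should therefore bond on the α-face and leave the angular methyl β, cis to C11. The step needs regioselectivity for C10 over C6 (thermodynamic enolate control in a protic medium) and this facial selectivity. It also needs the substrate to survive: the tertiary triethylsilyl ether resists methanolic hydroxide, the C8 oxygen is γ to the carbonyl so no β-elimination path exists, and C9 is not enolisable.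

Step 9
Reactants: 15 (4aR,5R,6R)-1,4a,6-trimethyl-6-(triethylsilyloxy)-5-vinyl-4,4a,5,6,7,8-hexahydronaphthalen-2(3H)-one
Product: 17 (4aS,5R,6R,8aR)-1,1,4a,6-tetramethyl-6-(triethylsilyloxy)-5-vinyloctahydronaphthalen-2(1H)-one, via lithium enolate 16 (not isolated)
Conditions: Li, NH3(l)/THF, t-BuOH (1.0 equiv), −78 °C; isoprene; then MeI, THF, −78 °C → rt
Reagents that add atoms: iodomethane CI
Why: Dissolving-metal reductive alkylation of a 4-methyl-4-en-3-one: two-electron reduction and protonation of C5 by t-BuOH anti to the 10β-methyl gives the trans-decalin (5α-H), and the regiodefined C3–C4 lithium enolate is C-methylated to the gem-dimethyl ketone; the isolated vinyl group and the silyl ether are not reduced.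

Step 10
Reactants: 18 1-(trimethylsilyl)propyne; 19 geranyl bromide
Product: 21 (E)-(6,10-dimethylundeca-5,9-dien-1-yn-1-yl)trimethylsilane, via propargyllithium 20 (not isolated)
Conditions: 18, n-BuLi, THF, −78 → −20 °C; then 19, −78 °C → rt
Reagents that add atoms: none
Why: Propargylic lithiation and SN2 alkylation of a primary allylic bromide; the silyl group blocks the alkyne terminus and suppresses allene formation, and the E-alkene of the geranyl unit is untouched.

Step 11
Reactants: 21 (E)-(6,10-dimethylundeca-5,9-dien-1-yn-1-yl)trimethylsilane
Product: 22 (E)-6,10-dimethylundeca-5,9-dien-1-yne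
Conditions: K2CO3 (cat.), MeOH, rt
Reagents that add atoms: none
Why: Base-catalysed methanolysis of the alkynyl C–Si bond.

Step 12
Reactants: 22 (E)-6,10-dimethylundeca-5,9-dien-1-yne
Product: 24 (1E,5E)-1-iodo-2,6,10-trimethylundeca-1,5,9-triene, via alkenylalane 23 (not isolated)
Conditions: Me3Al, Cp2ZrCl2 (0.25 equiv), CH2Cl2, 0 °C → rt; then I2, THF, −30 → 0 °C
Reagents that add atoms: trimethylaluminium C[Al](C)C; iodine II
Why: Zirconium-catalysed carboalumination (Negishi) adds CH3–Al syn across the terminal alkyne with methyl on the internal carbon, and iodinolysis with retention gives the E-iodide; the trisubstituted alkenes do not react.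

Step 13
Reactants: 17 (4aS,5R,6R,8aR)-1,1,4a,6-tetramethyl-6-(triethylsilyloxy)-5-vinyloctahydronaphthalen-2(1H)-one; 24 (1E,5E)-1-iodo-2,6,10-trimethylundeca-1,5,9-triene
Product: 26 (4aS,5R,6R,8aR)-1,1,4a,6-tetramethyl-6-(triethylsilyloxy)-5-[(3E,7E)-4,8,12-trimethyltrideca-3,7,11-trien-1-yl]octahydronaphthalen-2(1H)-one, via alkylborane 25 (not isolated)
Conditions: 9-BBN (1.3 equiv), THF, 0 °C → rt; H2O; then 24, PdCl2(dppf) (5 mol%), AsPh3, Cs2CO3, DMF/THF/H2O, rt
Reagents that add atoms: none
Why: 9-BBN adds anti-Markovnikov to the terminal vinyl group faster than it reduces the C3 ketone, which is flanked by the quaternary C4, and excess B–H is quenched before the triene is added; the B-alkyl Suzuki–Miyaura coupling (oxidative addition of the alkenyl iodide to zerovalent palladium, base-assisted transfer of the primary alkyl group, reductive elimination) forms C12–C13 with retention of the E geometry.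

Step 14
Reactants: 26 (4aS,5R,6R,8aR)-1,1,4a,6-tetramethyl-6-(triethylsilyloxy)-5-[(3E,7E)-4,8,12-trimethyltrideca-3,7,11-trien-1-yl]octahydronaphthalen-2(1H)-one
Product: 27 (4aS,5R,6R,8aR)-6-hydroxy-1,1,4a,6-tetramethyl-5-[(3E,7E)-4,8,12-trimethyltrideca-3,7,11-trien-1-yl]octahydronaphthalen-2(1H)-one (CNP0158964.2)
Conditions: Bu4NF, THF, rt → 40 °C
Reagents that add atoms: none
Why: Fluoride-induced Si–O cleavage under non-acidic conditions spares the triene and the tertiary alcohol; no stereocentre is affected.

## Compound list

1 | (R)-(−)-linalool, (3R)-3,7-dimethylocta-1,6-dien-3-ol | C=C[C@](C)(O)CCC=C(C)C | starting material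
2 | (R)-triethyl[(3,7-dimethylocta-1,6-dien-3-yl)oxy]silane | C=C[C@](C)(O[Si](CC)(CC)CC)CCC=C(C)C | intermediate
3 | secondary ozonide of 2, 3,3-dimethyl-5-[(3R)-3-methyl-3-(triethylsilyloxy)pent-4-en-1-yl]-1,2,4-trioxolane (ring carbon unassigned) | C=C[C@](C)(O[Si](CC)(CC)CC)CCC1OOC(C)(C)O1 | intermediate (not isolated)
4 | (R)-4-methyl-4-(triethylsilyloxy)hex-5-enal | C=C[C@](C)(O[Si](CC)(CC)CC)CCC=O | intermediate
5 | vinylmagnesium bromide | C=C[Mg]Br | starting material
6 | (6R)-6-methyl-6-(triethylsilyloxy)octa-1,7-dien-3-ol, both C3 epimers | C=C[C@](C)(O[Si](CC)(CC)CC)CCC(O)C=C | intermediate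
7 | (4R)-4-methyl-4-(triethylsilyloxy)cyclohex-2-en-1-ol, both C1 epimers | OC1C=C[C@](C)(O[Si](CC)(CC)CC)CC1 | intermediate
8 | (R)-4-methyl-4-(triethylsilyloxy)cyclohex-2-en-1-one | O=C1C=C[C@](C)(O[Si](CC)(CC)CC)CC1 | intermediate
9 | triethyl{[(1R,2R)-1-methyl-4-(trimethylsilyloxy)-2-vinylcyclohex-3-en-1-yl]oxy}silane (C5=C10 silyl enol ether, vinyl trans to the C8 oxygen) | C=C[C@@H]1C=C(O[Si](C)(C)C)CC[C@@]1(C)O[Si](CC)(CC)CC | intermediate
10 | lithium (4R,5R)-4-methyl-4-(triethylsilyloxy)-5-vinylcyclohex-1-en-1-olate (C5=C10 enolate) | C=C[C@@H]1C=C(O[Li])CC[C@@]1(C)O[Si](CC)(CC)CC | intermediate (not isolated)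
11 | (2R,3R,4R)-2,4-dimethyl-4-(triethylsilyloxy)-3-vinylcyclohexan-1-one (C10 methyl trans to vinyl, vinyl trans to the C8 oxygen) | C=C[C@@H]1[C@@H](C)C(=O)CC[C@@]1(C)O[Si](CC)(CC)CC | intermediate
12 | ethyl vinyl ketone (pent-1-en-3-one) | CCC(=O)C=C | starting material
13 | (2R,3R,4R)-2,4-dimethyl-2-(3-oxopentyl)-4-(triethylsilyloxy)-3-vinylcyclohexan-1-one | C=C[C@@H]1[C@@](C)(CCC(=O)CC)C(=O)CC[C@@]1(C)O[Si](CC)(CC)CC | intermediate (not isolated)
14 | 8a-hydroxy-1,4a,6-trimethyl-6-(triethylsilyloxy)-5-vinyloctahydronaphthalen-2(1H)-one (C8, C9, C10 as in 15; C4 and C5 unassigned) | C=C[C@@H]1[C@@]2(C)CCC(=O)C(C)C2(O)CC[C@@]1(C)O[Si](CC)(CC)CC | intermediate (not isolated)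
15 | (4aR,5R,6R)-1,4a,6-trimethyl-6-(triethylsilyloxy)-5-vinyl-4,4a,5,6,7,8-hexahydronaphthalen-2(3H)-one (4-methyl-4-en-3-one, 10β-methyl) | C=C[C@@H]1[C@@]2(C)CCC(=O)C(C)=C2CC[C@@]1(C)O[Si](CC)(CC)CC | intermediate
16 | lithium C3–C4 enolate of the 5α-H dihydro derivative of 15 | C=C[C@@H]1[C@@]2(C)CCC(O[Li])=C(C)[C@@H]2CC[C@@]1(C)O[Si](CC)(CC)CC | intermediate (not isolated)
17 | (4aS,5R,6R,8aR)-1,1,4a,6-tetramethyl-6-(triethylsilyloxy)-5-vinyloctahydronaphthalen-2(1H)-one | C=C[C@@H]1[C@@]2(C)CCC(=O)C(C)(C)[C@@H]2CC[C@@]1(C)O[Si](CC)(CC)CC | intermediate
18 | 1-(trimethylsilyl)propyne | CC#C[Si](C)(C)C | starting material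
19 | geranyl bromide, (E)-1-bromo-3,7-dimethylocta-2,6-diene | CC(C)=CCC/C(C)=C/CBr | starting material
20 | 3-(trimethylsilyl)prop-2-yn-1-yllithium | [Li]CC#C[Si](C)(C)C | intermediate (not isolated)
21 | (E)-(6,10-dimethylundeca-5,9-dien-1-yn-1-yl)trimethylsilane | CC(C)=CCC/C(C)=C/CCC#C[Si](C)(C)C | intermediate
22 | (E)-6,10-dimethylundeca-5,9-dien-1-yne | CC(C)=CCC/C(C)=C/CCC#C | intermediate
23 | dimethyl[(1E,5E)-2,6,10-trimethylundeca-1,5,9-trien-1-yl]alane | CC(C)=CCC/C(C)=C/CC/C(C)=C/[Al](C)C | intermediate (not isolated)
24 | (1E,5E)-1-iodo-2,6,10-trimethylundeca-1,5,9-triene | CC(C)=CCC/C(C)=C/CC/C(C)=C/I | intermediate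
25 | 9-[2-(C9 of the decalin of 17)ethyl]-9-borabicyclo[3.3.1]nonane (stereocentres as in 17) | C(C[C@@H]1[C@@]2(C)CCC(=O)C(C)(C)[C@@H]2CC[C@@]1(C)O[Si](CC)(CC)CC)B1C2CCCC1CCC2 | intermediate (not isolated)
26 | (4aS,5R,6R,8aR)-1,1,4a,6-tetramethyl-6-(triethylsilyloxy)-5-[(3E,7E)-4,8,12-trimethyltrideca-3,7,11-trien-1-yl]octahydronaphthalen-2(1H)-one | CC(C)=CCC/C(C)=C/CC/C(C)=C/CC[C@@H]1[C@@]2(C)CCC(=O)C(C)(C)[C@@H]2CC[C@@]1(C)O[Si](CC)(CC)CC | intermediate
27 | (4aS,5R,6R,8aR)-6-hydroxy-1,1,4a,6-tetramethyl-5-[(3E,7E)-4,8,12-trimethyltrideca-3,7,11-trien-1-yl]octahydronaphthalen-2(1H)-one (CNP0158964.2) | CC(C)=CCC/C(C)=C/CC/C(C)=C/CC[C@@H]1[C@@]2(C)CCC(=O)C(C)(C)[C@@H]2CC[C@@]1(C)O | target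

## Step count and least certain steps

Total step count: 14. Longest linear sequence: 11 steps (steps 1–9, 13, 14); the iodide branch (steps 10–12) is 3 steps.

**Step 8 (key step).** The most likely failure is competing Michael addition at the less hindered C6, or slow addition at the congested C10 while 12 polymerises. The tetrasubstituted enolate is penalised by allylic strain with the C9 vinyl group, and C10 lies between a carbonyl and a tertiary centre. Erosion of facial selectivity and partial loss of the silyl ether in hot methanolic hydroxide are lesser risks. Fallback, from 11 back to 15: 11 is condensed with (R)-1-phenylethylamine (4 Å sieves, toluene, 80 °C) to the imine F1. Its secondary-enamine tautomer forms toward the more substituted carbon and reacts there only, so it adds to 12 (THF, 40 °C) at C10 under neutral conditions to give the keto imine F2. The (R)-amine is the enantiomer whose established facial preference in this reaction type matches the substrate bias. Aqueous AcOH then releases diketone 13, now isolated, and NaOMe/MeOH closes and dehydrates it to 15.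

**Step 6.** The risk is poor facial discrimination at C9, because the directing centre C8 carries both a methyl and a silyloxy group and the preference for attack anti to oxygen rests on a conformational and stereoelectronic bias, not on a rigid template. Fallback, from 8 back to 11, with the face chosen by a catalyst: a Hayashi–Miyaura addition of vinylboronic acid pinacol ester ([Rh(cod)OH]2, (S)-BINAP, aqueous dioxane, 60 °C) gives the 3-vinyl ketone F3. (S)-BINAP is the enantiomer that delivers alkenyl groups to the required face of cyclohex-2-enones. Since this gives up the regiospecific enolate, C6 is then blocked by formylation (HCO2Et, NaH, THF) to the hydroxymethylene ketone F4. Its dianion (LiN(i-Pr)2, 2.2 equiv) is methylated at C10 with MeI to give F5, and aqueous KOH/MeOH removes the formyl group to return 11.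

**Step 9.** The likely failures are proton transfer to the enolate before alkylation (giving the monomethyl ketone), and further methylation at C2 by amide base formed in ammonia. Fallback, from 15 back to 17: the reduction (Li, NH3, t-BuOH) is quenched with TMSCl/Et3N instead of MeI, and the C3–C4 trimethylsilyl enol ether F6 is isolated. The enolate is then regenerated in THF with MeLi and methylated with MeI in the absence of ammonia.

**Step 13.** The risk is competitive reduction of the C3 ketone by 9-BBN during hydroboration of the hindered vinyl group, which would lower conversion to the borane and complicate the coupling. Fallback, from 17 back to 26: the ketone is first reduced with NaBH4 to the 3β-alcohol F7. Hydroboration with 9-BBN (2.2 equiv) and the same palladium coupling with 24 give the coupled alcohol F8, and Dess–Martin periodinane restores the ketone to give 26.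

**Step 2.** The risk is over-oxidation: ozone is only moderately selective between the trisubstituted alkene and the vinyl group, so cleavage of the vinyl group may compete near the end-point. Fallback, from 2 back to 4: mCPBA (1 equiv, NaHCO3, CH2Cl2, 0 °C) epoxidises only the trisubstituted alkene to give the epoxide F9, and H5IO6 in aqueous THF cleaves it to 4.

## Further compounds

F1 | step 8 | (R)-1-phenylethylamine imine of 11 | C=C[C@@H]1[C@@H](C)C(=N[C@H](C)c2ccccc2)CC[C@@]1(C)O[Si](CC)(CC)CC
F2 | step 8 | (R)-1-phenylethylamine imine (at C5) of diketone 13 | C=C[C@@H]1[C@@](C)(CCC(=O)CC)C(=N[C@H](C)c2ccccc2)CC[C@@]1(C)O[Si](CC)(CC)CC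
F3 | step 6 | (3S,4R)-4-methyl-4-(triethylsilyloxy)-3-vinylcyclohexan-1-one | C=C[C@@H]1CC(=O)CC[C@@]1(C)O[Si](CC)(CC)CC
F4 | step 6 | (4R,5S)-2-(hydroxymethylene)-4-methyl-4-(triethylsilyloxy)-5-vinylcyclohexan-1-one | C=C[C@@H]1CC(=O)C(=CO)C[C@@]1(C)O[Si](CC)(CC)CC
F5 | step 6 | (4R,5R,6R)-2-(hydroxymethylene)-4,6-dimethyl-4-(triethylsilyloxy)-5-vinylcyclohexan-1-one | C=C[C@@H]1[C@@H](C)C(=O)C(=CO)C[C@@]1(C)O[Si](CC)(CC)CC
F6 | step 9 | C3–C4 trimethylsilyl enol ether of the 5α-H dihydro derivative of 15 | C=C[C@@H]1[C@@]2(C)CCC(O[Si](C)(C)C)=C(C)[C@@H]2CC[C@@]1(C)O[Si](CC)(CC)CC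
F7 | step 13 | 3β-alcohol from reduction of 17 | C=C[C@@H]1[C@@]2(C)CC[C@H](O)C(C)(C)[C@@H]2CC[C@@]1(C)O[Si](CC)(CC)CC
F8 | step 13 | 3β-alcohol corresponding to 26 | CC(C)=CCC/C(C)=C/CC/C(C)=C/CC[C@@H]1[C@@]2(C)CC[C@H](O)C(C)(C)[C@@H]2CC[C@@]1(C)O[Si](CC)(CC)CC
F9 | step 2 | (R)-triethyl{[5-(3,3-dimethyloxiran-2-yl)-3-methylpent-1-en-3-yl]oxy}silane (epoxide carbon unassigned) | C=C[C@](C)(O[Si](CC)(CC)CC)CCC1OC1(C)C
A1 | alternative 1 | methyl 3β-(tert-butyldimethylsilyloxy)-5,8-epoxydrim-6-en-11-oate | COC(=O)[C@@H]1[C@@]2(C)CC[C@H](O[Si](C)(C)C(C)(C)C)C(C)(C)[C@]23C=C[C@@]1(C)O3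
A2 | alternative 1 | methyl (E)-6-(tert-butyldimethylsilyloxy)-3,7-dimethyl-7-(5-methylfuran-2-yl)oct-2-enoate | COC(=O)/C=C(\C)CC[C@H](O[Si](C)(C)C(C)(C)C)C(C)(C)c1ccc(C)o1
A3 | alternative 2 | methyl 3β-(tert-butyldimethylsilyloxy)-8α-hydroxy-13,14,15,16-tetranorlabdan-12-oate | COC(=O)C[C@@H]1[C@@]2(C)CC[C@H](O[Si](C)(C)C(C)(C)C)C(C)(C)[C@@H]2CC[C@@]1(C)O
A4 | alternative 2 | 8,9-seco keto enoate: ring A cyclohexane with the (E)-CH=CH–CO2CH3 arm and methyl on C10 and the 3-oxobutyl arm on C5 | COC(=O)/C=C/[C@@]1(C)CC[C@H](O[Si](C)(C)C(C)(C)C)C(C)(C)[C@@H]1CCC(C)=O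
A5 | alternative 3 | methyl 3β-(tert-butyldimethylsilyloxy)drima-5,8-dien-11-oate | COC(=O)C1=C(C)CC=C2C(C)(C)[C@@H](O[Si](C)(C)C(C)(C)C)CC[C@]12C
A6 | alternative 3 | tert-butyldimethyl[(2,2,4-trimethyl-3-vinylcyclohex-3-en-1-yl)oxy]silane | C=CC1=C(C)CC[C@H](O[Si](C)(C)C(C)(C)C)C1(C)C
A7 | alternative 3 | methyl but-2-ynoate | CC#CC(=O)OC
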